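**Retrosynthetic overview**

1. The strategy rests on ring B: its exocyclic C8=C17 methylene lies next to C9, whose C11 chain is axial (anti to the C10 methyl) and would epimerise beside a C8 ketone. The C6–C7 bond is therefore cut as a type 2 carbonyl-ene closure, which makes the methylene directly (aldehyde 25 → alcohol 26).
2. After the closure: removal of the C6 hydroxyl, desilylation, oxidation to the C2 ketone and C15 acid, reduction of C2 from the β face to the axial alcohol, isovalerylation.
3. Aldehyde 25 comes from δ-lactone 22 (MeLi, methylenation, oxidation). The lactone comes from hydroboration of the C5=C6 methylene of ester 19, which sets C5.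
4. Ester 19 comes from an Ireland–Claisen rearrangement of ester 15, which sets C9 and C10. Ester 15 is made from allylic alcohol 7 (from (4R,6R)-actinol, inverted at its carbinol) and acid 14 (from (S)-citronellol).
5. Ring order: ring A is taken from the chiral pool; ring B is closed last, in step 17.

Key step: step 17

**Remarks on the chemistry (assumptions)**

- Labdane numbering is used. α is the face of the decalin that carries the C10 methyl group, β the opposite face. The target then has 5β-H, the C11 chain 9β (axial in ring B), 2α-O (axial) and 13S; its descriptors are 2S,5R,9S,10R,13S.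
- TBS = tert-butyldimethylsilyl.
- C6 in 26 is drawn as the axial 6α alcohol, which a concerted ene geometry requires. It is removed in step 19, so the 6β epimer would serve equally.
- Lactol 23 is a mixture of C8 epimers in equilibrium with its open hydroxy ketone form.

**Ring A fragment**

Step 1
Reactants: 1 (4R,6R)-actinol
Product: 2 (1S,5R)-3,3,5-trimethyl-4-oxocyclohexyl 4-nitrobenzoate
Conditions: 4-O2NC6H4CO2H, PPh3, DIAD, THF, 0 °C → rt
Reagents that add atoms: 4-nitrobenzoic acid, O=C(O)c1ccc(cc1)[N+](=O)[O-]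
Why: Mitsunobu esterification should displace the activated axial hydroxyl by SN2 from the open equatorial side, inverting the carbinol (later C2) to the configuration that will steer step 12.

Step 2
Reactants: 2 (1S,5R)-3,3,5-trimethyl-4-oxocyclohexyl 4-nitrobenzoate
Product: 3 (4S,6R)-4-hydroxy-2,2,6-trimethylcyclohexan-1-one
Conditions: K2CO3, MeOH, rt
Reagents that add atoms: none
Why: Base-catalysed transesterification should free the alcohol; the all-equatorial cis isomer is the stable one, and the α-methyl centre is erased in step 4 in any case.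

Step 3
Reactants: 3 (4S,6R)-4-hydroxy-2,2,6-trimethylcyclohexan-1-one
Product: 4 (4S,6R)-4-(TBSO)-2,2,6-trimethylcyclohexan-1-one
Conditions: TBSCl, imidazole, DMF, rt
Reagents that add atoms: tert-butyldimethylsilyl chloride, CC(C)(C)[Si](C)(C)Cl
Why: Standard silylation of an unhindered equatorial secondary alcohol gives an ether that survives all steps up to step 20.

Step 4
Reactants: 4 (4S,6R)-4-(TBSO)-2,2,6-trimethylcyclohexan-1-one
Product: 5 (4S)-4-(TBSO)-2,6,6-trimethylcyclohex-1-en-1-yl trifluoromethanesulfonate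
Conditions: LiN(iPr)2, THF, −78 → 0 °C; PhNTf2, −78 °C → rt
Reagents that add atoms: N-phenylbis(trifluoromethanesulfonimide), O=S(=O)(N(c1ccccc1)S(=O)(=O)C(F)(F)F)C(F)(F)F
Why: The ketone has a single α-hydrogen, so enolisation and O-triflation can give only the tetrasubstituted enol triflate (later C5=C10).

Step 5
Reactants: 5 (4S)-4-(TBSO)-2,6,6-trimethylcyclohex-1-en-1-yl trifluoromethanesulfonate
Product: 6 methyl (4S)-4-(TBSO)-2,6,6-trimethylcyclohex-1-ene-1-carboxylate
Conditions: CO (1 atm), Pd(OAc)2 (cat.), PPh3, Et3N, MeOH, DMF, 60 °C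
Reagents that add atoms: carbon monoxide, [C-]#[O+]; methanol, CO
Why: Palladium-catalysed methoxycarbonylation: zerovalent palladium inserts into the vinyl C–OTf bond, CO inserts, and methanol cleaves the acyl complex, bringing in C6.

Step 6
Reactants: 6 methyl (4S)-4-(TBSO)-2,6,6-trimethylcyclohex-1-ene-1-carboxylate
Product: 7 [(4S)-4-(TBSO)-2,6,6-trimethylcyclohex-1-en-1-yl]methanol
Conditions: iBu2AlH, CH2Cl2, −78 → 0 °C; aq. potassium sodium tartrate
Reagents that add atoms: none
Why: iBu2AlH should reduce the hindered conjugated ester by 1,2-addition only, giving the primary allylic alcohol.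

**Side-chain acid**

Step 7
Reactants: 8 (S)-citronellol
Product: 9 (S)-citronellol TBS ether
Conditions: TBSCl, imidazole, CH2Cl2, rt
Reagents that add atoms: tert-butyldimethylsilyl chloride, CC(C)(C)[Si](C)(C)Cl
Why: Routine silylation of the primary alcohol, which becomes C15; the stereocentre becomes C13.

Step 8
Reactants: 9 (S)-citronellol TBS ether
Product: 11 (4S)-6-(TBSO)-4-methylhexan-1-ol, via aldehyde 10 (not isolated)
Conditions: O3, CH2Cl2/MeOH, −78 °C; NaBH4, −78 °C → rt
Reagents that add atoms: ozone, [O-][O+]=O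
Why: Ozonolysis cleaves the trisubstituted alkene, and borohydride reduces the ozonolysis products in the same flask to the primary alcohol.

Step 9
Reactants: 11 (4S)-6-(TBSO)-4-methylhexan-1-ol
Product: 12 tert-butyl{[(3S)-6-bromo-3-methylhexyl]oxy}dimethylsilane
Conditions: CBr4, PPh3, CH2Cl2, 0 °C
Reagents that add atoms: carbon tetrabromide, BrC(Br)(Br)Br
Why: The Appel reaction converts the primary alcohol into the bromide under neutral conditions that leave the silyl ether intact.

Step 10
Reactants: 12 tert-butyl{[(3S)-6-bromo-3-methylhexyl]oxy}dimethylsilane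
Product: 14 (5S)-7-(TBSO)-5-methylheptanoic acid, via Grignard reagent 13 (not isolated)
Conditions: Mg, THF, 40 °C; CO2, −20 °C; cold dilute HCl
Reagents that add atoms: carbon dioxide, O=C=O
Why: Carboxylation of the primary Grignard reagent adds the one carbon (C8) needed so that the acid α-carbon is C9.

**Coupling and precursor**

Step 11
Reactants: 7 [(4S)-4-(TBSO)-2,6,6-trimethylcyclohex-1-en-1-yl]methanol; 14 (5S)-7-(TBSO)-5-methylheptanoic acid
Product: 15 [(4S)-4-(TBSO)-2,6,6-trimethylcyclohex-1-en-1-yl]methyl (5S)-7-(TBSO)-5-methylheptanoate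
Conditions: DCC, DMAP (cat.), CH2Cl2, 0 °C → rt
Reagents that add atoms: none
Why: Steglich esterification joins the two fragments under neutral conditions that do not ionise the allylic alcohol.

Step 12
Reactants: 15 [(4S)-4-(TBSO)-2,6,6-trimethylcyclohex-1-en-1-yl]methyl (5S)-7-(TBSO)-5-methylheptanoate
Product: 19 methyl (2R,5S)-7-(TBSO)-2-[(1S,5R)-5-(TBSO)-1,3,3-trimethyl-2-methylidenecyclohexyl]-5-methylheptanoate, via silyl ketene acetal 16 (not isolated), via trimethylsilyl ester 17 (not isolated), via acid 18 (not isolated)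
Conditions: LiN(iPr)2, THF, −78 °C; Me3SiCl/Et3N, −78 °C → rt, then 60 °C; H2O; then Me3SiCHN2, MeOH/toluene, rt
Reagents that add atoms: trimethylsilyldiazomethane, C[Si](C)(C)C=[N+]=[N-]
Why: Ireland–Claisen rearrangement followed by esterification of the crude acid: kinetic enolisation in THF gives the (E)-silyl ketene acetal, which should rearrange through a chair, placing the C11 chain anti to the C10 methyl (sets C9); the 2β-OTBS group holds the cyclohexene in the half-chair in which it is pseudoequatorial, so the pseudoaxial C4 methyl shields the α face and the new C9–C10 bond forms on the β face (sets C10).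

Step 13
Reactants: 19 methyl ester of the rearranged acid
Product: 22 δ-lactone 2β,15-bis(TBSO)-7-oxa-17-norlabdan-8-one (trans-fused), via alkylborane 20 (not isolated), via hydroxy ester 21 (not isolated)
Conditions: BH3·THF, THF, 0 °C → rt; NaOH, H2O2, 0 °C; then PPTS (cat.), toluene, 80 °C
Reagents that add atoms: hydrogen peroxide, OO
Why: Hydroboration–oxidation then lactonisation: boron goes to the terminal C6, and hydrogen is delivered to C5 from the β face, anti to the two axial α-methyl groups on C4 and C10 (sets 5β-H); the resulting trans-diequatorial hydroxymethyl and ester arms close to the strain-free δ-lactone.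

Step 14
Reactants: 22 δ-lactone
Product: 23 lactol 2β,15-bis(TBSO)-7-oxalabdan-8-ol (C8 epimers)
Conditions: MeLi, THF, −78 → −40 °C; aq. NH4Cl
Reagents that add atoms: methyllithium, [Li]C
Why: Mono-addition of methyllithium to a lactone: the cyclic lithium hemiketal persists at low temperature, so a second addition is not expected, and C17 is installed.

Step 15
Reactants: 23 lactol
Product: 24 2β,15-bis(TBSO)-6,7-secolabd-7-en-6-ol (isopropenyl on C9, CH2OH on C5)
Conditions: Ph3PCH3Br, KOtBu, THF, 0 °C → 50 °C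
Reagents that add atoms: methyltriphenylphosphonium bromide, C[P+](c1ccccc1)(c1ccccc1)c1ccccc1.[Br-]
Why: Wittig methylenation of the open hydroxy ketone tautomer; the C9 methine is flanked by the quaternary C10, so the ylide should not deprotonate it competitively and C9 should stay intact.

Step 16
Reactants: 24 hydroxy alkene
Product: 25 2β,15-bis(TBSO)-6,7-secolabd-7-en-6-al
Conditions: Dess–Martin periodinane, NaHCO3, CH2Cl2, 0 °C → rt
Reagents that add atoms: none
Why: Buffered Dess–Martin oxidation gives the aldehyde without acid or base that could enolise C5 or trigger a premature cyclisation.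

**Key step and completion**

Step 17
Reactants: 25 2β,15-bis(TBSO)-6,7-secolabd-7-en-6-al
Product: 26 2β,15-bis(TBSO)-labd-8(17)-en-6α-ol
Conditions: Me2AlCl (2 equiv), CH2Cl2, −78 → −20 °C; aq. potassium sodium tartrate
Reagents that add atoms: none
Why: Me2AlCl binds the C6 aldehyde, the terminal CH2 (C7) of the 1,1-disubstituted alkene attacks C6 while a hydrogen of the C17 methyl passes to oxygen through a six-membered array fused across C6–C7–C8, and the aluminium alkoxide then loses methane; this is the Lewis acid-promoted type 2 intramolecular carbonyl-ene reaction, well known for making 3-methylenecyclohexanols from 5-methylhex-5-enals. Ring B closes in a 6-exo-trig sense at the carbonyl carbon through a chair in which the trans-diequatorial C5–C6 and C10–C9 bonds of ring A become the ring fusion, so no fusion centre is made or disturbed. The only new stereocentre is C6: the hydrogen transfer needs the C6–O bond axial (1,3 to C17 across the forming ring), which gives the 6α alcohol, syn to the C10 and axial C4 methyl groups; a stepwise closure would give the 6β epimer, and both are deoxygenated in steps 18 and 19. The step needs hydrogen abstraction from C17 and not from C7 or C9, which would move the double bond into ring B and, for C9, destroy that centre; because the tether is attached to the central carbon of the ene unit, only the methyl hydrogens can reach the oxygen in the cyclic array. It also needs C5 and the axial C9 centre to stay intact, which the non-basic, low-temperature conditions and the absence of any C8 carbonyl secure.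

Step 18
Reactants: 26 2β,15-bis(TBSO)-labd-8(17)-en-6α-ol
Product: 28 O-[2β,15-bis(TBSO)-labd-8(17)-en-6α-yl] S-methyl dithiocarbonate, via sodium xanthate 27 (not isolated)
Conditions: NaH, imidazole (cat.), THF, 0 → 50 °C; CS2; MeI, rt
Reagents that add atoms: carbon disulfide, S=C=S; iodomethane, CI
Why: Xanthate formation: the alkoxide of even a hindered axial alcohol adds to the small linear CS2, and S-methylation fixes the thiocarbonyl ester.

Step 19
Reactants: 28 xanthate
Product: 29 2β,15-bis(TBSO)-labd-8(17)-ene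
Conditions: Bu3SnH, AIBN (cat.), toluene, 100 °C
Reagents that add atoms: none
Why: Barton–McCombie deoxygenation: the secondary C6 radical is quenched by the stannane faster than it can add to the homoallylic double bond, so the methylene and all stereocentres are untouched.

Step 20
Reactants: 29 2β,15-bis(TBSO)-labd-8(17)-ene
Product: 30 labd-8(17)-ene-2β,15-diol
Conditions: Bu4NF, THF, rt → 45 °C
Reagents that add atoms: none
Why: Fluoride cleaves both silyl ethers without acid, which could isomerise the exocyclic alkene.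

Step 21
Reactants: 30 labd-8(17)-ene-2β,15-diol
Product: 31 2-oxolabd-8(17)-en-15-oic acid
Conditions: CrO3, H2SO4, H2O, acetone, 0 °C
Reagents that add atoms: water, O
Why: Jones oxidation takes the primary alcohol through the aldehyde hydrate to the acid and the secondary alcohol to the ketone in one operation; the C2 ketone has no epimerisable neighbour.

Step 22
Reactants: 31 2-oxolabd-8(17)-en-15-oic acid
Product: 32 2α-hydroxylabd-8(17)-en-15-oic acid
Conditions: LiBH(sBu)3 (3 equiv), THF, −78 → 0 °C; NaOH, H2O2; HCl to pH 3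
Reagents that add atoms: none
Why: Hydride reduction under steric approach control: the axial (α) trajectory to C2 is blocked by the syn-axial methyl groups on C4 and C10, so the bulky hydride should arrive from the β face and give the axial 2α alcohol (sets C2); the acid is carried as its lithium salt.

Step 23
Reactants: 32 2α-hydroxylabd-8(17)-en-15-oic acid; 33 isovaleryl chloride
Product: 35 (2S,5R,9S,10R,13S)-2-(3-methylbutanoyloxy)labd-8(17)-en-15-oic acid (target CNP0168901.1), via mixed anhydride 34 (not isolated)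
Conditions: pyridine, DMAP (cat.), CH2Cl2, rt → 40 °C; then THF/H2O, NaHCO3, rt; HCl to pH 3
Reagents that add atoms: none
Why: DMAP-catalysed acylation with excess acid chloride esterifies the hindered axial alcohol; the carboxyl group is acylated to a mixed anhydride at the same time, and this is hydrolysed selectively in the aqueous bicarbonate stage.

**Compound list**

1 | (4R,6R)-4-hydroxy-2,2,6-trimethylcyclohexan-1-one ((4R,6R)-actinol) | CC1(C)C[C@H](O)C[C@@H](C)C1=O | starting material
2 | (1S,5R)-3,3,5-trimethyl-4-oxocyclohexyl 4-nitrobenzoate | CC1(C)C[C@@H](OC(=O)c2ccc(cc2)[N+](=O)[O-])C[C@@H](C)C1=O | intermediate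
3 | (4S,6R)-4-hydroxy-2,2,6-trimethylcyclohexan-1-one | CC1(C)C[C@@H](O)C[C@@H](C)C1=O | intermediate
4 | (4S,6R)-4-(TBSO)-2,2,6-trimethylcyclohexan-1-one | CC1(C)C[C@@H](O[Si](C)(C)C(C)(C)C)C[C@@H](C)C1=O | intermediate
5 | (4S)-4-(TBSO)-2,6,6-trimethylcyclohex-1-en-1-yl trifluoromethanesulfonate | CC1=C(OS(=O)(=O)C(F)(F)F)C(C)(C)C[C@@H](O[Si](C)(C)C(C)(C)C)C1 | intermediate
6 | methyl (4S)-4-(TBSO)-2,6,6-trimethylcyclohex-1-ene-1-carboxylate | CC1=C(C(=O)OC)C(C)(C)C[C@@H](O[Si](C)(C)C(C)(C)C)C1 | intermediate
7 | [(4S)-4-(TBSO)-2,6,6-trimethylcyclohex-1-en-1-yl]methanol | CC1=C(CO)C(C)(C)C[C@@H](O[Si](C)(C)C(C)(C)C)C1 | intermediate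
8 | (S)-citronellol, (3S)-3,7-dimethyloct-6-en-1-ol | C[C@@H](CCC=C(C)C)CCO | starting material
9 | (S)-citronellol TBS ether | C[C@@H](CCC=C(C)C)CCO[Si](C)(C)C(C)(C)C | intermediate
10 | (4S)-6-(TBSO)-4-methylhexanal | C[C@@H](CCC=O)CCO[Si](C)(C)C(C)(C)C | intermediate
11 | (4S)-6-(TBSO)-4-methylhexan-1-ol | C[C@@H](CCCO)CCO[Si](C)(C)C(C)(C)C | intermediate
12 | tert-butyl{[(3S)-6-bromo-3-methylhexyl]oxy}dimethylsilane | C[C@@H](CCCBr)CCO[Si](C)(C)C(C)(C)C | intermediate
13 | Grignard reagent of 12 | C[C@@H](CCC[Mg]Br)CCO[Si](C)(C)C(C)(C)C | intermediate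
14 | (5S)-7-(TBSO)-5-methylheptanoic acid | C[C@@H](CCCC(=O)O)CCO[Si](C)(C)C(C)(C)C | intermediate
15 | [(4S)-4-(TBSO)-2,6,6-trimethylcyclohex-1-en-1-yl]methyl (5S)-7-(TBSO)-5-methylheptanoate | CC1=C(COC(=O)CCC[C@H](C)CCO[Si](C)(C)C(C)(C)C)C(C)(C)C[C@@H](O[Si](C)(C)C(C)(C)C)C1 | intermediate
16 | (E)-trimethylsilyl ketene acetal of 15 (C11 chain cis to the allylic oxygen) | CC1=C(CO/C(O[Si](C)(C)C)=C\CC[C@H](C)CCO[Si](C)(C)C(C)(C)C)C(C)(C)C[C@@H](O[Si](C)(C)C(C)(C)C)C1 | intermediate
17 | trimethylsilyl ester of acid 18 | C[Si](C)(C)OC(=O)[C@H](CC[C@H](C)CCO[Si](C)(C)C(C)(C)C)[C@]1(C)C[C@H](O[Si](C)(C)C(C)(C)C)CC(C)(C)C1=C | intermediate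
18 | (2R,5S)-7-(TBSO)-2-[(1S,5R)-5-(TBSO)-1,3,3-trimethyl-2-methylidenecyclohexyl]-5-methylheptanoic acid | OC(=O)[C@H](CC[C@H](C)CCO[Si](C)(C)C(C)(C)C)[C@]1(C)C[C@H](O[Si](C)(C)C(C)(C)C)CC(C)(C)C1=C | intermediate
19 | methyl ester of 18 | COC(=O)[C@H](CC[C@H](C)CCO[Si](C)(C)C(C)(C)C)[C@]1(C)C[C@H](O[Si](C)(C)C(C)(C)C)CC(C)(C)C1=C | intermediate
20 | primary alkylborane from 19 (BH2 on C6, 5β-H) | COC(=O)[C@H](CC[C@H](C)CCO[Si](C)(C)C(C)(C)C)[C@]1(C)C[C@H](O[Si](C)(C)C(C)(C)C)CC(C)(C)[C@H]1CB | intermediate
21 | hydroxy ester (CH2OH on C5, 5β-H) | COC(=O)[C@H](CC[C@H](C)CCO[Si](C)(C)C(C)(C)C)[C@]1(C)C[C@H](O[Si](C)(C)C(C)(C)C)CC(C)(C)[C@H]1CO | intermediate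
22 | δ-lactone, 2β,15-bis(TBSO)-7-oxa-17-norlabdan-8-one | O=C1[C@H](CC[C@H](C)CCO[Si](C)(C)C(C)(C)C)[C@]2(C)C[C@H](O[Si](C)(C)C(C)(C)C)CC(C)(C)[C@H]2CO1 | intermediate
23 | lactol, 2β,15-bis(TBSO)-7-oxalabdan-8-ol (C8 epimers) | CC1(O)[C@H](CC[C@H](C)CCO[Si](C)(C)C(C)(C)C)[C@]2(C)C[C@H](O[Si](C)(C)C(C)(C)C)CC(C)(C)[C@H]2CO1 | intermediate
24 | 2β,15-bis(TBSO)-6,7-secolabd-7-en-6-ol | C=C(C)[C@H](CC[C@H](C)CCO[Si](C)(C)C(C)(C)C)[C@]1(C)C[C@H](O[Si](C)(C)C(C)(C)C)CC(C)(C)[C@H]1CO | intermediate
25 | 2β,15-bis(TBSO)-6,7-secolabd-7-en-6-al (key-step precursor) | C=C(C)[C@H](CC[C@H](C)CCO[Si](C)(C)C(C)(C)C)[C@]1(C)C[C@H](O[Si](C)(C)C(C)(C)C)CC(C)(C)[C@H]1C=O | intermediate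
26 | 2β,15-bis(TBSO)-labd-8(17)-en-6α-ol (key-step product) | C=C1C[C@H](O)[C@@H]2C(C)(C)C[C@@H](O[Si](C)(C)C(C)(C)C)C[C@@]2(C)[C@H]1CC[C@H](C)CCO[Si](C)(C)C(C)(C)C | intermediate
27 | sodium O-alkyl dithiocarbonate of 26 | C=C1C[C@H](OC(=S)[S-])[C@@H]2C(C)(C)C[C@@H](O[Si](C)(C)C(C)(C)C)C[C@@]2(C)[C@H]1CC[C@H](C)CCO[Si](C)(C)C(C)(C)C.[Na+] | intermediate
28 | S-methyl xanthate of 26 | C=C1C[C@H](OC(=S)SC)[C@@H]2C(C)(C)C[C@@H](O[Si](C)(C)C(C)(C)C)C[C@@]2(C)[C@H]1CC[C@H](C)CCO[Si](C)(C)C(C)(C)C | intermediate
29 | 2β,15-bis(TBSO)-labd-8(17)-ene | C=C1CC[C@@H]2C(C)(C)C[C@@H](O[Si](C)(C)C(C)(C)C)C[C@@]2(C)[C@H]1CC[C@H](C)CCO[Si](C)(C)C(C)(C)C | intermediate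
30 | labd-8(17)-ene-2β,15-diol | C=C1CC[C@@H]2C(C)(C)C[C@@H](O)C[C@@]2(C)[C@H]1CC[C@H](C)CCO | intermediate
31 | 2-oxolabd-8(17)-en-15-oic acid | C=C1CC[C@@H]2C(C)(C)CC(=O)C[C@@]2(C)[C@H]1CC[C@H](C)CC(=O)O | intermediate
32 | 2α-hydroxylabd-8(17)-en-15-oic acid | C=C1CC[C@@H]2C(C)(C)C[C@H](O)C[C@@]2(C)[C@H]1CC[C@H](C)CC(=O)O | intermediate
33 | isovaleryl chloride (3-methylbutanoyl chloride) | CC(C)CC(Cl)=O | starting material
34 | mixed anhydride of 35 with 3-methylbutanoic acid | C=C1CC[C@@H]2C(C)(C)C[C@H](OC(=O)CC(C)C)C[C@@]2(C)[C@H]1CC[C@H](C)CC(=O)OC(=O)CC(C)C | intermediate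
35 | (2S,5R,9S,10R,13S)-2-(3-methylbutanoyloxy)labd-8(17)-en-15-oic acid, CNP0168901.1 | C=C1CC[C@@H]2C(C)(C)C[C@H](OC(=O)CC(C)C)C[C@@]2(C)[C@H]1CC[C@H](C)CC(=O)O | target

**Step count**

Total: 23 steps. Longest linear sequence: 19 steps (steps 1–6 and 11–23); the side-chain acid takes 4 steps (7–10).

**Three steps most likely to fail**

Step 17 (carbonyl-ene closure). The aluminium-bound aldehyde oxygen must sit axial between the C10 and axial C4 methyl groups to reach a C17 hydrogen. If that geometry is not reached, the closure may turn stepwise, with proton loss toward C7 or C9 or chloride capture at C8, or methyl transfer from aluminium to the aldehyde may take over. The fallback sets out from lactone 22 and returns at 29. Double addition of Me3SiCH2MgCl/CeCl3 in THF should give the bis(trimethylsilylmethyl) carbinol F1, which on silica gel undergoes Peterson elimination to the allylsilane alcohol F2. Dess–Martin oxidation gives the allylsilane aldehyde F3. BF3·OEt2 at −78 °C then closes ring B by an intramolecular Hosomi–Sakurai reaction: C7 attacks C6 through an open transition state and silicon leaves from C17, so no hydrogen transfer is needed and the double bond can only end exocyclic. This should give mainly the equatorial 6β alcohol F4, whose xanthate F5 (NaH, CS2, MeI) is reduced with Bu3SnH to 29.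

Step 12 (Ireland–Claisen rearrangement). Bond formation at the tetrasubstituted C10 terminus is slow, so the silyl ketene acetal may decompose or pass through a boat array, and attack on the α face may compete; either would erode the C9/C10 relationship. The fallback sets out from allylic alcohol 7 and bromide 12 and returns at lactone 22. Johnson–Claisen rearrangement of 7 with MeC(OMe)3 and catalytic propionic acid at 140 °C should give the C9-unsubstituted ester F6 (same β-face preference, thermally robust, no C9 centre at stake). Hydroboration–oxidation gives the hydroxy ester F7, which lactonises to the lactone F8. In parallel, 12 is dehydrobrominated with KOtBu in DMSO to the terminal alkene F9, ozonolysis with NaBH4 work-up gives the five-carbon alcohol F10, and iodine, PPh3 and imidazole give the iodide F11. Alkylation of the lithium enolate of F8 (LiN(iPr)2, THF/DMPU) with F11 should occur axially, anti to the adjacent C10 methyl, putting the C11 chain in the 9β position and giving 22.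

Step 15 (methylenation of the lactol). The hemiketal may be reluctant to open, and the ylide may enolise the hindered methyl ketone instead of adding, giving low conversion or loss of integrity at C9. The fallback sets out from lactol 23 and returns at 24. The non-basic organocerium reagent from Me3SiCH2Li and CeCl3 should add to the open ketone to give the β-hydroxysilane F12, and KH in THF then effects Peterson elimination to 24.

**Further compounds**

F1 | step 17 | bis(trimethylsilylmethyl) carbinol from lactone 22 | C[Si](C)(C)CC(O)(C[Si](C)(C)C)[C@H](CC[C@H](C)CCO[Si](C)(C)C(C)(C)C)[C@]1(C)C[C@H](O[Si](C)(C)C(C)(C)C)CC(C)(C)[C@H]1CO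
F2 | step 17 | allylsilane alcohol, 17-(trimethylsilyl) analogue of 24 | C=C(C[Si](C)(C)C)[C@H](CC[C@H](C)CCO[Si](C)(C)C(C)(C)C)[C@]1(C)C[C@H](O[Si](C)(C)C(C)(C)C)CC(C)(C)[C@H]1CO
F3 | step 17 | allylsilane aldehyde, 17-(trimethylsilyl) analogue of 25 | C=C(C[Si](C)(C)C)[C@H](CC[C@H](C)CCO[Si](C)(C)C(C)(C)C)[C@]1(C)C[C@H](O[Si](C)(C)C(C)(C)C)CC(C)(C)[C@H]1C=O
F4 | step 17 | 2β,15-bis(TBSO)-labd-8(17)-en-6β-ol | C=C1C[C@@H](O)[C@@H]2C(C)(C)C[C@@H](O[Si](C)(C)C(C)(C)C)C[C@@]2(C)[C@H]1CC[C@H](C)CCO[Si](C)(C)C(C)(C)C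
F5 | step 17 | S-methyl xanthate of F4 | C=C1C[C@@H](OC(=S)SC)[C@@H]2C(C)(C)C[C@@H](O[Si](C)(C)C(C)(C)C)C[C@@]2(C)[C@H]1CC[C@H](C)CCO[Si](C)(C)C(C)(C)C
F6 | step 12 | methyl 2-[5-(TBSO)-1,3,3-trimethyl-2-methylidenecyclohexyl]acetate (C9 unsubstituted) | COC(=O)C[C@]1(C)C[C@H](O[Si](C)(C)C(C)(C)C)CC(C)(C)C1=C
F7 | step 12 | hydroxy ester from F6 (CH2OH on C5, 5β-H) | COC(=O)C[C@]1(C)C[C@H](O[Si](C)(C)C(C)(C)C)CC(C)(C)[C@H]1CO
F8 | step 12 | C9-unsubstituted δ-lactone | O=C1C[C@]2(C)C[C@H](O[Si](C)(C)C(C)(C)C)CC(C)(C)[C@H]2CO1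
F9 | step 12 | tert-butyldimethyl{[(3S)-3-methylhex-5-en-1-yl]oxy}silane | C[C@@H](CC=C)CCO[Si](C)(C)C(C)(C)C
F10 | step 12 | 5-(TBSO)-3-methylpentan-1-ol | C[C@@H](CCO)CCO[Si](C)(C)C(C)(C)C
F11 | step 12 | tert-butyl[(5-iodo-3-methylpentyl)oxy]dimethylsilane | C[C@@H](CCI)CCO[Si](C)(C)C(C)(C)C
F12 | step 15 | β-hydroxysilane from lactol 23 | C[Si](C)(C)CC(C)(O)[C@H](CC[C@H](C)CCO[Si](C)(C)C(C)(C)C)[C@]1(C)C[C@H](O[Si](C)(C)C(C)(C)C)CC(C)(C)[C@H]1CO
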